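The carbocyclic ring C4–C5–C6–C1–C7–C8 of the target, numbered as a spiro[2-oxabicyclo[2.2.2]octane-8,2'-oxane], is a Diels–Alder retron. C8 (spiro, ether O) and C4 (quaternary, lactone C=O) form an exocyclic β-alkoxyacrylate on the oxane. C7–C1–C6–C5, with the lactone oxygen on C1 and the ketone on C5, is a 1,3-dioxygenated diene. A diisopropylsilyl acetal joins the diene oxygen to the oxane C4' hydroxyl (later the acetate), so one silicon-tethered type 2 intramolecular cycloaddition forms C7–C8 and C4–C5 and sets C4, C7 and C8. The precursor is an acyclic bis(silyloxy)diene hung on a 2-alkylidene-oxane.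

Key step: step 7

Remark: labels C1–C8 and C2'–C6' are the locants of the target's spiro name and denote the same atoms in every intermediate; the C6 methyl of the target (pointing toward the lactone bridge) is assumed to be the thermodynamically preferred epimer next to the C5 ketone.

Step 1
Reactants: 1 (R)-4-benzyl-3-propanoyl-1,3-oxazolidin-2-one; 2 propanoyl chloride
Product: 4 (R)-4-benzyl-3-[(S)-2-methyl-3-oxopentanoyl]-1,3-oxazolidin-2-one, via lithium enolate 3 (not isolated)
Conditions: LiN(iPr)2, THF, −78 °C; then EtCOCl, −78 °C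
Reagents that add atoms: propanoyl chloride, CCC(=O)Cl
Why: Evans acylation of the chelated lithium Z-enolate, in which the acid chloride should attack the face opposite the benzyl group and so set the (S) methine (later C3'), the product being protected from epimerisation by allylic strain.

Step 2
Reactants: 4; 5 acetaldehyde
Product: 7 (R)-4-benzyl-3-[(2S,4R,5S)-5-hydroxy-2,4-dimethyl-3-oxohexanoyl]-1,3-oxazolidin-2-one, via divalent tin enolate 6 (not isolated)
Conditions: Sn(OTf)2, Et3N, CH2Cl2, −20 °C; then MeCHO, −78 °C
Reagents that add atoms: acetaldehyde, CC=O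
Why: Evans β-ketoimide aldol reaction of the divalent tin Z-enolate, whose closed transition state should give the 4,5-syn aldol while the existing methyl-bearing centre directs the 2,4-anti relationship, setting C5' and C6'.

Step 3
Reactants: 7
Product: 9 (3S,4R,5S,6S)-4-hydroxy-3,5,6-trimethyloxan-2-one, via diol imide 8 (not isolated)
Conditions: Me4NBH(OAc)3, MeCN/AcOH (1:1), −20 °C; then DBU (0.2 equiv), CH2Cl2, 23 °C
Reagents that add atoms: none
Why: Evans–Saksena reduction, in which hydride delivered from the borate bound to the existing hydroxyl should give the 1,3-anti diol (C4'), followed by lactonisation of the δ-hydroxyl onto the imide with release of the auxiliary.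

Step 4
Reactants: 9; 10 methyl propanoate
Product: 12 methyl (E)-2-[(3S,4R,5S,6S)-4-hydroxy-3,5,6-trimethyloxan-2-ylidene]propanoate, via lactol 11 (not isolated)
Conditions: MeCH2CO2Me and LiN(iPr)2 (3.2 equiv each), THF, −78 °C, AcOH quench; then camphorsulfonic acid (0.1 equiv), 4 Å molecular sieves, PhMe, 50 °C
Reagents that add atoms: methyl propanoate, CCC(=O)OC
Why: Claisen-type addition of the ester enolate to the lactone (the hydroxyl carried as its alkoxide) and acid-catalysed dehydration of the lactol through the oxocarbenium ion should give the conjugated exocyclic enol ether under thermodynamic control, with the ester anti to the ring oxygen (E) as in β-alkoxycrotonates.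

Step 5
Reactants: 13 pentan-3-one; 14 ethyl formate; 15 tert-butyl(chloro)dimethylsilane
Product: 17 (E)-1-[tert-butyl(dimethyl)silyl]oxy-2-methylpent-1-en-3-one, via sodium enolate 16 (not isolated)
Conditions: NaH, HCO2Et, Et2O, 0 to 23 °C; then TBSCl, THF, 0 °C
Reagents that add atoms: ethyl formate, CCOC=O; tert-butyl(chloro)dimethylsilane, CC(C)(C)[Si](C)(C)Cl
Why: crossed Claisen formylation of the ketone followed by O-silylation of the sodium enolate at the less hindered, aldehyde-derived oxygen should give the (E)-β-silyloxy enone.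

Step 6
Reactants: 12; 17; 18 dichlorodi(propan-2-yl)silane
Product: 21 tethered triene, the mixed di(propan-2-yl)silyl acetal between the oxane hydroxyl of 12 and the (2Z,4E)-dienol of 17, via chlorosilyl ether 19 (not isolated), via lithium dienolate 20 (not isolated)
Conditions: 12, iPr2SiCl2 (1.5 equiv), imidazole, CH2Cl2, 0 °C, excess silane removed in vacuo; separately 17, LiN(SiMe3)2, THF, −78 °C; then the chlorosilane, −78 to 0 °C
Reagents that add atoms: dichlorodi(propan-2-yl)silane, CC(C)[Si](Cl)(Cl)C(C)C
Why: O-silylation of the kinetic cross-conjugated lithium enolate by the alkoxychlorosilane (silyl acetal tether formation), the ethyl ketone with a branched alkenyl group being expected to give the Z enolate so that the future C7 methyl is "outside" on the diene.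

Step 7
Reactants: 21
Product: 22 silicon-bridged cycloadduct: cyclohexene with a C1=C6 enol ether whose C1 oxygen is joined through Si(iPr)2 to the oxane C4' oxygen; C4 bears Me and CO2Me, C5 bears OTBS (cis to the C7 methyl); C4, C7, C8 and C3'–C6' configured as in the target
Conditions: PhMe (0.01 M), 2,6-di-tert-butyl-4-methylphenol (cat.), base-washed sealed tube, 160 °C
Reagents that add atoms: none
Why: On heating, the s-cis 1,3-bis(silyloxy)diene and the exocyclic β-alkoxyacrylate should combine in a concerted, asynchronous [4+2] cycloaddition, the nucleophilic diene terminus C7 bonding to the alkoxy-bearing β-carbon C8 and the silyloxy-bearing terminus C5 to the α-carbon C4. The closest known reaction type is the silicon-tethered type 2 intramolecular Diels–Alder reaction of a 2-silyloxydiene linked to an alkenyl alcohol through a dialkylsilyl acetal. The cyclohexene ring closes in the Diels–Alder mode, and the eight-membered silyl acetal ring closes as the bridged (meta) ring of a bicyclo[5.3.1] system with a bridgehead enol ether. C8 is set by the tether, which can reach the alkene only from the oxane face that carries the C4' oxygen; C7 is set by the Z enol ether (methyl outside) together with the tether-enforced endo position of C3', which places the methyl cis to C3' and to the ester; C4 follows from the E geometry of the dienophile, and the C5 centre (OTBS cis to the C7 methyl) is removed later. The step needs regioselectivity, which diene and dienophile polarity and the tether length both favour, and face selectivity, which the 1,3-cis relation between the C4' oxygen and the new C8–C7 bond secures. In the reacting conformer the C3' methyl should be axial to relieve allylic strain, which also turns the C4' oxygen axial toward the diene.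

Step 8
Reactants: 22
Product: 23 keto alcohol: methyl cyclohexanecarboxylate with C1 ketone, C6 methyl cis to the C7 methyl, C5 OTBS, quaternary C4 (Me, CO2Me), spiro at C8 to the 4'-hydroxy-3',5',6'-trimethyloxane
Conditions: Bu4NF, AcOH (1:1), THF, 0 °C
Reagents that add atoms: none
Why: buffered fluoride desilylation should cleave the strained silyl enol ether and the remaining silyl ether faster than the hindered secondary TBS ether, the enolate being protonated at C6 from the face opposite the ester, C3' and OTBS (methyl equatorial), while the buffer suppresses β-elimination of the C8 ring oxygen.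

Step 9
Reactants: 23
Product: 25 bicyclic lactone alcohol: the target skeleton with C5 H/OTBS (silyloxy toward the lactone bridge) in place of the ketone and a free C4' hydroxyl, via hydroxy ester 24 (not isolated)
Conditions: NaBH4, CeCl3·7H2O, MeOH, −78 °C; then pyridinium p-toluenesulfonate (0.2 equiv), 4 Å molecular sieves, PhMe, 80 °C
Reagents that add atoms: none
Why: Luche reduction in which hydride should attack C1 from the face opposite the syn-axial C8–C3' and C5–OTBS bonds and the ester, placing the new hydroxyl cis to the ester, followed by acid-catalysed lactonisation of the cis-4-hydroxycyclohexanecarboxylate to the bridged δ-lactone.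

Step 10
Reactants: 25; 26 acetic anhydride
Product: 27 C4' acetate of 25
Conditions: Ac2O, pyridine, 4-(dimethylamino)pyridine (cat.), CH2Cl2, 23 °C
Reagents that add atoms: acetic anhydride, CC(=O)OC(C)=O
Why: nucleophile-catalysed acylation of the only free (equatorial secondary) hydroxyl, with no change at any stereocentre.

Step 11
Reactants: 27
Product: 28 C5 alcohol (5-hydroxy analogue of the target)
Conditions: HF·pyridine, THF, 23 °C
Reagents that add atoms: none
Why: acidic fluoride desilylation should remove the hindered secondary TBS ether while leaving acetate and lactone untouched.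

Step 12
Reactants: 28
Product: 29 (1S,4R,6S,7R,8S,3'S,4'R,5'R,6'S)-3',4,5',6,6',7-hexamethyl-3,5-dioxospiro[2-oxabicyclo[2.2.2]octane-8,2'-oxan]-4'-yl acetate (target)
Conditions: Dess–Martin periodinane, NaHCO3, CH2Cl2, 23 °C
Reagents that add atoms: none
Why: Dess–Martin oxidation of the hindered secondary alcohol under buffered, near-neutral conditions should give the C5 ketone without β-elimination of the lactone oxygen, C6 keeping its thermodynamically preferred configuration.

Compound list
1 | (R)-4-benzyl-3-propanoyl-1,3-oxazolidin-2-one | CCC(=O)N1[C@H](Cc2ccccc2)COC1=O | starting material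
2 | propanoyl chloride | CCC(=O)Cl | starting material
3 | lithium (Z)-enolate of 1 | C/C=C(\[O-])N1[C@H](Cc2ccccc2)COC1=O.[Li+] | intermediate
4 | (R)-4-benzyl-3-[(S)-2-methyl-3-oxopentanoyl]-1,3-oxazolidin-2-one | CCC(=O)[C@H](C)C(=O)N1[C@H](Cc2ccccc2)COC1=O | intermediate
5 | acetaldehyde | CC=O | starting material
6 | divalent tin (Z)-enolate of 4 (triflate on tin) | C/C=C(\O[Sn]OS(=O)(=O)C(F)(F)F)[C@H](C)C(=O)N1[C@H](Cc2ccccc2)COC1=O | intermediate
7 | (R)-4-benzyl-3-[(2S,4R,5S)-5-hydroxy-2,4-dimethyl-3-oxohexanoyl]-1,3-oxazolidin-2-one | O=C([C@H](C)C(=O)N1[C@H](Cc2ccccc2)COC1=O)[C@H](C)[C@H](C)O | intermediate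
8 | (R)-4-benzyl-3-[(2S,3R,4R,5S)-3,5-dihydroxy-2,4-dimethylhexanoyl]-1,3-oxazolidin-2-one | O[C@@H]([C@H](C)C(=O)N1[C@H](Cc2ccccc2)COC1=O)[C@H](C)[C@H](C)O | intermediate
9 | (3S,4R,5S,6S)-4-hydroxy-3,5,6-trimethyloxan-2-one | O[C@@H]1[C@H](C)[C@H](C)OC(=O)[C@H]1C | intermediate
10 | methyl propanoate | CCC(=O)OC | starting material
11 | methyl 2-[(3S,4R,5S,6S)-2,4-dihydroxy-3,5,6-trimethyloxan-2-yl]propanoate (lactol, mixture at C2 and the side-chain carbon) | O[C@@H]1[C@H](C)[C@H](C)OC(O)(C(C)C(=O)OC)[C@H]1C | intermediate
12 | methyl (E)-2-[(3S,4R,5S,6S)-4-hydroxy-3,5,6-trimethyloxan-2-ylidene]propanoate | O[C@@H]1[C@H](C)[C@H](C)O/C(=C(\C)C(=O)OC)[C@H]1C | intermediate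
13 | pentan-3-one | CCC(=O)CC | starting material
14 | ethyl formate | CCOC=O | starting material
15 | tert-butyl(chloro)dimethylsilane | CC(C)(C)[Si](C)(C)Cl | starting material
16 | sodium 2-methyl-3-oxopent-1-en-1-olate | CCC(=O)C(C)=C[O-].[Na+] | intermediate
17 | (E)-1-[tert-butyl(dimethyl)silyl]oxy-2-methylpent-1-en-3-one | CCC(=O)/C(C)=C/O[Si](C)(C)C(C)(C)C | intermediate
18 | dichlorodi(propan-2-yl)silane | CC(C)[Si](Cl)(Cl)C(C)C | starting material
19 | chlorodi(propan-2-yl)silyl ether of 12 | CC(C)[Si](Cl)(O[C@@H]1[C@H](C)[C@H](C)O/C(=C(\C)C(=O)OC)[C@H]1C)C(C)C | intermediate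
20 | lithium (2Z,4E)-5-[tert-butyl(dimethyl)silyl]oxy-4-methylpenta-2,4-dien-3-olate | C/C=C(\[O-])/C(C)=C/O[Si](C)(C)C(C)(C)C.[Li+] | intermediate
21 | tethered triene (silyl acetal of 12 and the dienol of 17; oxane stereocentres as in 12, diene 2Z,4E, alkylidene E) | C/C=C(\O[Si](C(C)C)(C(C)C)O[C@@H]1[C@H](C)[C@H](C)O/C(=C(\C)C(=O)OC)[C@H]1C)/C(C)=C/O[Si](C)(C)C(C)(C)C | intermediate
22 | silicon-bridged Diels–Alder adduct | CC(C)[Si]1(C(C)C)O[C@@H]2[C@H](C)[C@H](C)O[C@]3([C@H](C)C(O1)=C(C)[C@H](O[Si](C)(C)C(C)(C)C)[C@]3(C)C(=O)OC)[C@H]2C | intermediate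
23 | keto alcohol (C1 ketone, C5 OTBS, C4' OH) | O[C@@H]1[C@H](C)[C@H](C)O[C@]2([C@H](C)C(=O)[C@H](C)[C@H](O[Si](C)(C)C(C)(C)C)[C@]2(C)C(=O)OC)[C@H]1C | intermediate
24 | hydroxy ester (C1 OH cis to CO2Me) | O[C@@H]1[C@H](C)[C@H](C)O[C@]2([C@H](C)[C@H](O)[C@H](C)[C@H](O[Si](C)(C)C(C)(C)C)[C@]2(C)C(=O)OC)[C@H]1C | intermediate
25 | bicyclic lactone alcohol (C5 OTBS, C4' OH) | O[C@@H]1[C@H](C)[C@H](C)O[C@]2([C@H](C)[C@@H]3OC(=O)[C@@]2(C)[C@@H](O[Si](C)(C)C(C)(C)C)[C@H]3C)[C@H]1C | intermediate
26 | acetic anhydride | CC(=O)OC(C)=O | starting material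
27 | C4' acetate, C5 OTBS | CC(=O)O[C@@H]1[C@H](C)[C@H](C)O[C@]2([C@H](C)[C@@H]3OC(=O)[C@@]2(C)[C@@H](O[Si](C)(C)C(C)(C)C)[C@H]3C)[C@H]1C | intermediate
28 | C4' acetate, C5 alcohol | CC(=O)O[C@@H]1[C@H](C)[C@H](C)O[C@]2([C@H](C)[C@@H]3OC(=O)[C@@]2(C)[C@@H](O)[C@H]3C)[C@H]1C | intermediate
29 | (1S,4R,6S,7R,8S,3'S,4'R,5'R,6'S)-3',4,5',6,6',7-hexamethyl-3,5-dioxospiro[2-oxabicyclo[2.2.2]octane-8,2'-oxan]-4'-yl acetate | CC(=O)O[C@@H]1[C@H](C)[C@H](C)O[C@]2([C@H](C)[C@@H]3OC(=O)[C@@]2(C)C(=O)[C@H]3C)[C@H]1C | target

Total steps: 12. Longest linear sequence: 11 steps (steps 1–4 and 6–12).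

Steps most likely to fail

Step 7. The cycloaddition may stall because the tetrasubstituted, donor-substituted alkene is shielded and the oxane must leave its best chair to let the tether reach, or the silyl acetal may hydrolyse before ring closure. The fallback gives up the tether and makes the same two bonds by an intermolecular Diels–Alder reaction under high pressure. It sets out from 12 and 17: alcohol 12 would be capped as triethylsilyl ether F1 (Et3SiCl, imidazole), and enone 17 converted into (1E,3Z)-bis(silyloxy)diene F2 (LiN(SiMe3)2, Me3SiCl, THF, −78 °C). F1 and F2 would be combined at about 12 kbar (CH2Cl2, 25 °C) to untethered cycloadduct F3. Buffered Bu4NF as in step 8 would remove the enol and triethylsilyl groups and return to the route at 23. Face selectivity would then rest on equatorial approach to the alkylidene oxane and would have to be checked.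

Step 4. The basic ester enolate may enolise the lactone instead of adding (return of 9 or epimerisation at C3'), and under acid the free C4' hydroxyl may close onto the ester in competition with dehydration. The fallback replaces the addition–dehydration by a direct carbonyl olefination. It sets out from 9: silylation (TBSOTf, 2,6-lutidine) would give silyl ether F4, and a Wittig reaction with methyl 2-(triphenylphosphoranylidene)propanoate (PhMe, 140 °C, sealed tube) would give alkylidene oxane F5, the E isomer being separated or reached by trace-acid equilibration. Bu4NF would then return to the route at 12.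

Step 9. Hydride may be delivered to the other face of the C1 ketone if the cyclohexanone adopts a different conformation, giving an alcohol trans to the ester that cannot lactonise. The fallback closes the lactone with inversion instead of retention. It sets out from 23: the epimeric hydroxy ester F6 would be cleaved to hydroxy acid F7 (Me3SnOH, 1,2-dichloroethane, 80 °C) and closed by an intramolecular Mitsunobu reaction (PPh3, diisopropyl azodicarboxylate, THF), which inverts C1 and returns to the route at 25.

Further compounds
F1 | step 7 | triethylsilyl ether of 12 | CC[Si](CC)(CC)O[C@@H]1[C@H](C)[C@H](C)O/C(=C(\C)C(=O)OC)[C@H]1C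
F2 | step 7 | (1E,3Z)-1-[tert-butyl(dimethyl)silyl]oxy-2-methyl-3-(trimethylsilyloxy)penta-1,3-diene | C/C=C(\O[Si](C)(C)C)/C(C)=C/O[Si](C)(C)C(C)(C)C
F3 | step 7 | untethered cycloadduct (C1 OSiMe3 enol ether, C4' OSiEt3, C5 OTBS) | CC[Si](CC)(CC)O[C@@H]1[C@H](C)[C@H](C)O[C@]2([C@H](C)C(O[Si](C)(C)C)=C(C)[C@H](O[Si](C)(C)C(C)(C)C)[C@]2(C)C(=O)OC)[C@H]1C
F4 | step 4 | tert-butyldimethylsilyl ether of 9 | CC(C)(C)[Si](C)(C)O[C@@H]1[C@H](C)[C@H](C)OC(=O)[C@H]1C
F5 | step 4 | tert-butyldimethylsilyl ether of 12 | CC(C)(C)[Si](C)(C)O[C@@H]1[C@H](C)[C@H](C)O/C(=C(\C)C(=O)OC)[C@H]1C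
F6 | step 9 | C1 epimer of hydroxy ester 24 | O[C@@H]1[C@H](C)[C@H](C)O[C@]2([C@H](C)[C@@H](O)[C@H](C)[C@H](O[Si](C)(C)C(C)(C)C)[C@]2(C)C(=O)OC)[C@H]1C
F7 | step 9 | hydroxy acid from F6 | O[C@@H]1[C@H](C)[C@H](C)O[C@]2([C@H](C)[C@@H](O)[C@H](C)[C@H](O[Si](C)(C)C(C)(C)C)[C@]2(C)C(=O)O)[C@H]1C
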